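The cycloheptane ring (C1–C5, C6, C10) is cut at C1–C10 and C5–C6. C1–C5, with the C5 methyl and oxygen at C1 and C4, are the ring carbons of 2-methylcyclopentane-1,3-dione, and C6=C10 is the double bond of a cyclopentene that already holds the quaternary C9. Enone–alkene photocycloaddition followed by retro-aldol opening fuses these two five-membered rings into the cis-fused cycloheptane-1,4-dione and sets C6 and C10 in one operation. The partners are the triethylsilyl enol ether of the dione and (S)-N,N-dimethyl-2-(1-methylcyclopent-2-en-1-yl)acetamide. Fragmentation is run aprotically, so the dione emerges with C4 still held as its C4–C5 enol ether.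

Key step: step 4

Atom labels (target numbering): ring carbons C1 (bears =CH2), C2, C3, C4, C5 (CMe2), C6, C7, C8, C9 (quaternary), C10; side chain C11 (CH on C9) and C16 (its CH2O); lactone C12 (ring CH on C11), C13 (OCH2), C14 (C=O), C15 (CHO).
"Hydroazulenyl" below means the cis-fused 1,4,4-trimethyl-8-methylidenedecahydroazulen-1-yl group of the target, attached through C9, with H6, H10 and the C9 side chain on one face and the C9 methyl on the other (absolute configuration as in the SMILES).
Remark: in the 1,4-dione the C1 carbonyl adjoins the neopentyl-like C10 and is the more hindered one, so the two carbonyls are told apart by the enolate that the fragmentation creates, not by reagent approach.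
Remark: the side-chain terminus (C16) is carried as the dimethylamide delivered by the Claisen step; it is a spectator in the key step and later becomes the acid that carries the auxiliary.
Assumption: the CBS reduction follows its usual model (alkenyl arm as the large group); if the sense proves opposite, the antipodal catalyst is used.
Remark: any minor-enantiomer material from step 1 becomes a diastereomer once the auxiliary is attached (17, 19) and is removed there.

Step 1
Reactants: 1 3-methylcyclopent-2-en-1-one
Product: 2 (S)-3-methylcyclopent-2-en-1-ol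
Conditions: (R)-1-methyl-3,3-diphenyltetrahydro-1H,3H-pyrrolo[1,2-c][1,3,2]oxazaborole (the (R)-methyl CBS catalyst, 10 mol %), catecholborane, toluene, −78 °C; aq. NaOH work-up
Reagents that add atoms: none
Why: Corey–Bakshi–Shibata reduction: with the alkenyl arm of the enone in the large-group position of the catalyst–borane complex, hydride is delivered to one carbonyl face only and sets the carbinol centre as S.

Step 2
Reactants: 2 (S)-3-methylcyclopent-2-en-1-ol
Product: 4 (S)-N,N-dimethyl-2-(1-methylcyclopent-2-en-1-yl)acetamide, via ketene N,O-acetal 3 (not isolated)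
Conditions: CH3C(OCH3)2N(CH3)2 (3 equiv), xylene, 140 °C, MeOH distilled off
Reagents that add atoms: N,N-dimethylacetamide dimethyl acetal, CC(OC)(OC)N(C)C
Why: Eschenmoser–Claisen rearrangement: the [3,3] shift of 3 is suprafacial on the ring, so the acetamide carbon bonds to C9 on the face that carried the C–O bond, and the carbinol chirality becomes that of the quaternary centre while the alkene moves to C6=C10.

Step 3
Reactants: 5 2-methylcyclopentane-1,3-dione
Product: 6 2-methyl-3-(triethylsilyloxy)cyclopent-2-en-1-one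
Conditions: Et3SiCl, Et3N, CH2Cl2, 0 °C → rt
Reagents that add atoms: chlorotriethylsilane, CC[Si](Cl)(CC)CC
Why: O-Silylation of the enol form of the 1,3-dione gives the vinylogous silyl ester that acts as the photoactive enone.

Step 4
Reactants: 4 (S)-N,N-dimethyl-2-(1-methylcyclopent-2-en-1-yl)acetamide; 6 2-methyl-3-(triethylsilyloxy)cyclopent-2-en-1-one
Product: 9 C4 triethylsilyl enol ether (C4=C5) of the cis-fused bicyclo[5.3.0]decane-1,4-dione (C1 ketone free; C5 CH3; C9 CH3 and CH2CONMe2), via cyclobutane photoadduct 7 (not isolated), via sulfonium enolate 8 (not isolated)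
Conditions: hν (medium-pressure Hg lamp, Pyrex, λ > 300 nm), 4 (3 equiv, excess recovered), CH2Cl2, −30 °C; concentrate; (Me2N)3S+ Me3SiF2− (1.1 equiv), THF, −78 °C; then Et3SiCl, −78 → 0 °C; chromatography on Et3N-deactivated silica
Reagents that add atoms: chlorotriethylsilane, CC[Si](Cl)(CC)CC
Why: Pyrex-filtered light excites enone 6, whose triplet adds to the C6=C10 bond of 4 through a 1,4-biradical that closes to cyclobutane 7 (bonds C1–C10 and C5–C6); fluoride then removes the silyl group from the C1 oxygen and the strained β-keto alkoxide cleaves its C1–C5 bond by retro-aldol, the closest known reaction type being the de Mayo photocycloaddition–retro-aldol sequence. The cyclobutane closes by radical recombination of the biradical, and the seven-membered ring is formed not by cyclisation but by two-carbon ring expansion when the bond common to the cyclobutane and the cyclopentanone breaks. C6 and C10 are both created in the cycloaddition: their cis relation is imposed by the four-membered ring, and their sense relative to C9 comes from approach of the enone to the alkene face bearing the C9 methyl, away from the larger CH2CONMe2 arm. The step needs head-to-head orientation (oxygenated carbon to C10), which is favoured because the oxygen-bearing enone carbon is the slimmer terminus and takes the neopentyl-like C10 while the methyl-bearing carbon bonds to the open C6. Aprotic fragmentation with immediate silylation keeps the enolate at C4–C5 where the bond scission placed it, so the more hindered C1 carbonyl is left free and the regiochemistry for the later C5 methylation is stored in enol ether 9.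

Step 5
Reactants: 9 C4 triethylsilyl enol ether of the cis-fused 1,4-dione
Product: 10 C1-methylidene C4 triethylsilyl enol ether (C1=CH2; C4=C5 enol ether; amide unchanged)
Conditions: Ph3PCH3Br, KN(SiMe3)2, toluene, 0 → 80 °C
Reagents that add atoms: methyltriphenylphosphonium bromide, C[P+](c1ccccc1)(c1ccccc1)c1ccccc1.[Br-]
Why: Wittig methylenation: C1 is the only carbonyl that can react with the ylide because C4 is locked as the silyl enol ether and the tertiary amide is inert, so no reagent-based choice between the two ring carbonyls is needed.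

Step 6
Reactants: 10 C1-methylidene C4 triethylsilyl enol ether
Product: 12 N,N-dimethyl-2-(C4-oxo-hydroazulenyl)acetamide (C4 ketone; C5 now CMe2), via sulfonium enolate 11 (not isolated)
Conditions: (Me2N)3S+ Me3SiF2− (1.1 equiv), MeI (5 equiv), THF, −78 → 0 °C
Reagents that add atoms: iodomethane, CI
Why: Fluoride-triggered regiospecific enolate alkylation of a silyl enol ether: desilylation releases the C4–C5 enolate in the presence of iodomethane, which methylates C5 before the enolate can migrate and so builds the gem-dimethyl carbon (no stereocentre is created).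

Step 7
Reactants: 12 N,N-dimethyl-2-(C4-oxo-hydroazulenyl)acetamide
Product: 15 2-(hydroazulenyl)acetic acid, via C4 hydrazone 13 (not isolated), via deoxygenated amide 14 (not isolated)
Conditions: N2H4·H2O, KOH, diethylene glycol, 130 °C then 205 °C (water distilled off), N2; then dilute HCl to pH 3
Reagents that add atoms: potassium hydroxide, [K+].[OH-]
Why: Wolff–Kishner reduction (Huang-Minlon variant) converts the hindered C4 ketone into CH2 through hydrazone 13, and the same hot alkali hydrolyses the dimethylamide to the acid, while the isolated 1,1-disubstituted alkene is inert to both.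

Step 8
Reactants: 15 2-(hydroazulenyl)acetic acid
Product: 17 (R)-4-benzyl-3-[2-(hydroazulenyl)acetyl]-1,3-oxazolidin-2-one, via mixed pivalic anhydride 16 (not isolated)
Conditions: t-BuCOCl, Et3N, THF, −20 °C; then (R)-4-benzyl-1,3-oxazolidin-2-one, LiCl, −20 °C → rt
Reagents that add atoms: (R)-4-benzyl-1,3-oxazolidin-2-one, O=C1OC[C@@H](Cc2ccccc2)N1
Why: N-Acylation of the Evans oxazolidinone through a mixed pivalic anhydride: the auxiliary attacks the substrate carbonyl, which is far less hindered than the pivaloyl one.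

Step 9
Reactants: 17 (R)-4-benzyl-3-[2-(hydroazulenyl)acetyl]-1,3-oxazolidin-2-one
Product: 19 tert-butyl (3R)-4-[(R)-4-benzyl-2-oxo-1,3-oxazolidin-3-yl]-3-(hydroazulenyl)-4-oxobutanoate, via sodium enolate 18 (not isolated)
Conditions: NaN(SiMe3)2, THF, −78 °C; BrCH2CO2t-Bu, −78 → −40 °C
Reagents that add atoms: tert-butyl bromoacetate, CC(C)(C)OC(=O)CBr
Why: Evans asymmetric alkylation: the chelated Z-enolate 18 is alkylated on the face opposite the benzyl group of the (R)-auxiliary, which fixes C11 in the configuration of the target.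

Step 10
Reactants: 19 alkylated imide
Product: 20 tert-butyl (3R)-3-(hydroazulenyl)-4-hydroxybutanoate
Conditions: LiBH4, H2O (1.1 equiv), Et2O, 0 °C
Reagents that add atoms: none
Why: Reductive cleavage of the N-acyl oxazolidinone with lithium borohydride converts the imide carbonyl into the C16 primary alcohol and releases the auxiliary, the tert-butyl ester being too slow to reduce or to lactonise under these conditions.

Step 11
Reactants: 20 tert-butyl (3R)-3-(hydroazulenyl)-4-hydroxybutanoate
Product: 21 tert-butyl (3R)-4-(tert-butyldimethylsilyloxy)-3-(hydroazulenyl)butanoate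
Conditions: t-BuMe2SiCl, imidazole, DMF, rt
Reagents that add atoms: tert-butyl(chloro)dimethylsilane, CC(C)(C)[Si](C)(C)Cl
Why: Silyl ether protection of the primary alcohol prevents lactonisation and O-alkylation in the following enolate step.

Step 12
Reactants: 21 silyl ether tert-butyl ester
Product: 23 4-allyl 1-tert-butyl (2R)-2-[(1R)-2-(tert-butyldimethylsilyloxy)-1-(hydroazulenyl)ethyl]butanedioate, via lithium enolate 22 (not isolated)
Conditions: LiN(i-Pr)2, THF–DMPU, −78 °C; BrCH2CO2CH2CH=CH2, −78 → −30 °C
Reagents that add atoms: allyl bromoacetate, C=CCOC(=O)CBr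
Why: Substrate-controlled ester enolate alkylation: allylic 1,3-strain keeps the C11–H bond in the plane of enolate 22, so the bromoacetate approaches C12 anti to the bulky C9 ring system, which gives the C11/C12 relationship of the target.

Step 13
Reactants: 23 allyl tert-butyl diester
Product: 24 (3R)-4-tert-butoxy-3-[(1R)-2-(tert-butyldimethylsilyloxy)-1-(hydroazulenyl)ethyl]-4-oxobutanoic acid
Conditions: Pd(PPh3)4 (5 mol %), morpholine, THF, rt; dilute citric acid work-up
Reagents that add atoms: none
Why: Tsuji–Trost deallylation: zerovalent palladium ionises the allyl ester and morpholine traps the allyl group, which frees the C14 acid without touching the tert-butyl ester, the silyl ether or the alkene.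

Step 14
Reactants: 24 mono-tert-butyl succinic acid
Product: 26 (4R)-4-[(1R)-2-(tert-butyldimethylsilyloxy)-1-(hydroazulenyl)ethyl]oxolan-2-one, via hydroxy acid 25 (not isolated)
Conditions: LiEt3BH (4 equiv), THF, 0 °C → rt; then 1 M HCl to pH 3; pyridinium p-toluenesulfonate (cat.), CH2Cl2, rt
Reagents that add atoms: none
Why: Chemoselective hydride reduction then lactonisation: the lithium carboxylate at C14 is inert to triethylborohydride while the C13 tert-butyl ester is reduced to the alcohol, and hydroxy acid 25 closes to the γ-lactone on acidification.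

Step 15
Reactants: 26 silyl ether lactone
Product: 28 (3S,4R)-4-[(1R)-2-(tert-butyldimethylsilyloxy)-1-(hydroazulenyl)ethyl]-3-hydroxyoxolan-2-one, via potassium enolate 27 (not isolated)
Conditions: KN(SiMe3)2, THF, −78 °C; trans-2-(phenylsulfonyl)-3-phenyloxaziridine, −78 °C; aq. NH4Cl
Reagents that add atoms: trans-2-(phenylsulfonyl)-3-phenyloxaziridine, O=S(=O)(c1ccccc1)N1OC1c1ccccc1
Why: Davis oxidation of a lactone enolate: the oxaziridine transfers oxygen to C15 of enolate 27 on the face away from the C12 substituent, so the hydroxyl is trans to it as in the target.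

Step 16
Reactants: 28 silyl ether hydroxy lactone
Product: 29 (3S,4R)-3-hydroxy-4-[(1R)-2-hydroxy-1-(hydroazulenyl)ethyl]oxolan-2-one
Conditions: HF·pyridine, pyridine, THF, 0 °C → rt
Reagents that add atoms: none
Why: Fluoride desilylation under weakly acidic conditions frees the C16 alcohol and avoids base that could epimerise C15 or move the lactone.

Step 17
Reactants: 29 diol lactone
Product: 30 CNP0234964.1, (3S,4R)-4-[(1R)-2-acetoxy-1-(hydroazulenyl)ethyl]-2-oxooxolan-3-yl acetate
Conditions: Ac2O, pyridine, 4-(dimethylamino)pyridine (cat.), CH2Cl2, 0 °C → rt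
Reagents that add atoms: acetic anhydride, CC(=O)OC(C)=O
Why: Acyl transfer catalysed by 4-(dimethylamino)pyridine acetylates the primary C16 and the secondary C15 hydroxyl together and completes the target.

Compound list
1 | 3-methylcyclopent-2-en-1-one | CC1=CC(=O)CC1 | starting material
2 | (S)-3-methylcyclopent-2-en-1-ol | O[C@@H]1C=C(C)CC1 | intermediate
3 | ketene N,O-acetal of 2 (1-(dimethylamino)vinyl ether) | C=C(N(C)C)O[C@@H]1C=C(C)CC1 | intermediate (not isolated)
4 | (S)-N,N-dimethyl-2-(1-methylcyclopent-2-en-1-yl)acetamide | C1=CCC[C@@]1(C)CC(=O)N(C)C | intermediate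
5 | 2-methylcyclopentane-1,3-dione | CC1C(=O)CCC1=O | starting material
6 | 2-methyl-3-(triethylsilyloxy)cyclopent-2-en-1-one | CC1=C(O[Si](CC)(CC)CC)CCC1=O | intermediate
7 | cis-anti-cis cyclobutane photoadduct (C1–OSiEt3, C4 ketone, C5 methyl; bonds C1–C10 and C5–C6) | CC[Si](CC)(CC)O[C@]12CCC(=O)[C@@]1(C)[C@@H]1CC[C@@](C)(CC(=O)N(C)C)[C@@H]12 | intermediate (not isolated)
8 | tris(dimethylamino)sulfonium C4–C5 enolate of the cis-fused 1,4-dione | [O-]C1=C(C)[C@@H]2CC[C@@](C)(CC(=O)N(C)C)[C@@H]2C(=O)CC1.CN(C)[S+](N(C)C)N(C)C | intermediate (not isolated)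
9 | C4 triethylsilyl enol ether of the cis-fused bicyclo[5.3.0]decane-1,4-dione (C1 ketone free) | CC[Si](CC)(CC)OC1=C(C)[C@@H]2CC[C@@](C)(CC(=O)N(C)C)[C@@H]2C(=O)CC1 | intermediate
10 | C1-methylidene C4 triethylsilyl enol ether | CC[Si](CC)(CC)OC1=C(C)[C@@H]2CC[C@@](C)(CC(=O)N(C)C)[C@@H]2C(=C)CC1 | intermediate
11 | tris(dimethylamino)sulfonium C4–C5 enolate of the C1-methylidene ketone | [O-]C1=C(C)[C@@H]2CC[C@@](C)(CC(=O)N(C)C)[C@@H]2C(=C)CC1.CN(C)[S+](N(C)C)N(C)C | intermediate (not isolated)
12 | N,N-dimethyl-2-(C4-oxo-hydroazulenyl)acetamide | C=C1CCC(=O)C(C)(C)[C@@H]2CC[C@@](C)(CC(=O)N(C)C)[C@H]12 | intermediate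
13 | C4 hydrazone of 12 | C=C1CCC(=NN)C(C)(C)[C@@H]2CC[C@@](C)(CC(=O)N(C)C)[C@H]12 | intermediate (not isolated)
14 | N,N-dimethyl-2-(hydroazulenyl)acetamide | C=C1CCCC(C)(C)[C@@H]2CC[C@@](C)(CC(=O)N(C)C)[C@H]12 | intermediate (not isolated)
15 | 2-(hydroazulenyl)acetic acid | C=C1CCCC(C)(C)[C@@H]2CC[C@@](C)(CC(=O)O)[C@H]12 | intermediate
16 | mixed anhydride of 15 with pivalic acid | C=C1CCCC(C)(C)[C@@H]2CC[C@@](C)(CC(=O)OC(=O)C(C)(C)C)[C@H]12 | intermediate (not isolated)
17 | (R)-4-benzyl-3-[2-(hydroazulenyl)acetyl]-1,3-oxazolidin-2-one | C=C1CCCC(C)(C)[C@@H]2CC[C@@](C)(CC(=O)N3[C@H](Cc4ccccc4)COC3=O)[C@H]12 | intermediate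
18 | sodium Z-enolate of 17 | C=C1CCCC(C)(C)[C@@H]2CC[C@@](C)(/C=C(\[O-])N3[C@H](Cc4ccccc4)COC3=O)[C@H]12.[Na+] | intermediate (not isolated)
19 | tert-butyl (3R)-4-[(R)-4-benzyl-2-oxo-1,3-oxazolidin-3-yl]-3-(hydroazulenyl)-4-oxobutanoate | C=C1CCCC(C)(C)[C@@H]2CC[C@@](C)([C@@H](CC(=O)OC(C)(C)C)C(=O)N3[C@H](Cc4ccccc4)COC3=O)[C@H]12 | intermediate
20 | tert-butyl (3R)-3-(hydroazulenyl)-4-hydroxybutanoate | C=C1CCCC(C)(C)[C@@H]2CC[C@@](C)([C@@H](CC(=O)OC(C)(C)C)CO)[C@H]12 | intermediate
21 | tert-butyl (3R)-4-(tert-butyldimethylsilyloxy)-3-(hydroazulenyl)butanoate | C=C1CCCC(C)(C)[C@@H]2CC[C@@](C)([C@@H](CC(=O)OC(C)(C)C)CO[Si](C)(C)C(C)(C)C)[C@H]12 | intermediate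
22 | lithium enolate of 21 | C=C1CCCC(C)(C)[C@@H]2CC[C@@](C)([C@@H](C=C([O-])OC(C)(C)C)CO[Si](C)(C)C(C)(C)C)[C@H]12.[Li+] | intermediate (not isolated)
23 | 4-allyl 1-tert-butyl (2R)-2-[(1R)-2-(tert-butyldimethylsilyloxy)-1-(hydroazulenyl)ethyl]butanedioate | C=C1CCCC(C)(C)[C@@H]2CC[C@@](C)([C@@H]([C@@H](CC(=O)OCC=C)C(=O)OC(C)(C)C)CO[Si](C)(C)C(C)(C)C)[C@H]12 | intermediate
24 | (3R)-4-tert-butoxy-3-[(1R)-2-(tert-butyldimethylsilyloxy)-1-(hydroazulenyl)ethyl]-4-oxobutanoic acid | C=C1CCCC(C)(C)[C@@H]2CC[C@@](C)([C@@H]([C@@H](CC(=O)O)C(=O)OC(C)(C)C)CO[Si](C)(C)C(C)(C)C)[C@H]12 | intermediate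
25 | (3R,4R)-5-(tert-butyldimethylsilyloxy)-4-(hydroazulenyl)-3-(hydroxymethyl)pentanoic acid | C=C1CCCC(C)(C)[C@@H]2CC[C@@](C)([C@@H]([C@@H](CC(=O)O)CO)CO[Si](C)(C)C(C)(C)C)[C@H]12 | intermediate (not isolated)
26 | (4R)-4-[(1R)-2-(tert-butyldimethylsilyloxy)-1-(hydroazulenyl)ethyl]oxolan-2-one | C=C1CCCC(C)(C)[C@@H]2CC[C@@](C)([C@H](CO[Si](C)(C)C(C)(C)C)[C@@H]3COC(=O)C3)[C@H]12 | intermediate
27 | potassium enolate of 26 | C=C1CCCC(C)(C)[C@@H]2CC[C@@](C)([C@H](CO[Si](C)(C)C(C)(C)C)[C@@H]3COC([O-])=C3)[C@H]12.[K+] | intermediate (not isolated)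
28 | (3S,4R)-4-[(1R)-2-(tert-butyldimethylsilyloxy)-1-(hydroazulenyl)ethyl]-3-hydroxyoxolan-2-one | C=C1CCCC(C)(C)[C@@H]2CC[C@@](C)([C@H](CO[Si](C)(C)C(C)(C)C)[C@@H]3COC(=O)[C@H]3O)[C@H]12 | intermediate
29 | (3S,4R)-3-hydroxy-4-[(1R)-2-hydroxy-1-(hydroazulenyl)ethyl]oxolan-2-one | C=C1CCCC(C)(C)[C@@H]2CC[C@@](C)([C@H](CO)[C@@H]3COC(=O)[C@H]3O)[C@H]12 | intermediate
30 | CNP0234964.1, (3S,4R)-4-[(1R)-2-acetoxy-1-(hydroazulenyl)ethyl]-2-oxooxolan-3-yl acetate | C=C1CCCC(C)(C)[C@@H]2CC[C@@](C)([C@H](COC(C)=O)[C@@H]3COC(=O)[C@H]3OC(C)=O)[C@H]12 | target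

Total step count: 17. Longest linear sequence: 16 (steps 1, 2 and 4–17; step 3 is the side branch).

Steps most likely to fail

Step 4. Two processes can erode it: the bimolecular cycloaddition may discriminate only moderately between the two alkene faces and the two orientations, and proton exchange between the fluoride-generated enolate and not yet desilylated ketone may move the enolate before it is silylated. Face and orientation isomers are removed by chromatography at 9. If the enolate capture is not clean, the fallback sets out from photoadduct 7 and gives up the capture. Buffered protic desilylation (Bu4N+ F−, AcOH, THF) gives the free cis-fused 1,4-dione F1. Its less hindered C4 carbonyl is ketalised (ethylene glycol, p-TsOH, benzene, reflux) to the mono-dioxolane F2. C1 is methylenated (Ph3P=CH2, toluene, 80 °C) to the methylidene dioxolane F3, and the acetal is hydrolysed (pyridinium p-toluenesulfonate, wet acetone) to the C1-methylidene C4 ketone F4. C5 is then methylated through the thermodynamic potassium enoxyborate (KH, BEt3, THF; MeI), which returns to the route at 12.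

Step 9. C-Alkylation of the enolate next to the quaternary C9 may be slower than decomposition of the sodium enolate. The fallback sets out from acid 15 and drops the auxiliary. The enediolate (LiN(i-Pr)2, 2.2 equiv, THF–DMPU, 0 °C) is alkylated with tert-butyl bromoacetate to the succinic half ester F5, formed as both C11 epimers. Only the free acid is reduced (i-BuOCOCl, N-methylmorpholine; then NaBH4, THF–H2O), giving 20 together with its C11 epimer F6. The two are separated by chromatography, and the route is rejoined at 20.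

Step 12. Facial discrimination of the acyclic enolate may be insufficient, giving the C12 epimer. The fallback sets out from 20 and uses a ring template. Lactonisation (pyridinium p-toluenesulfonate, toluene, 80 °C) gives the β-substituted γ-lactone F7. Its enolate (LiN(i-Pr)2, −78 °C) is alkylated with allyl bromoacetate trans to the ring substituent, giving the trans lactone allyl ester F8, and deallylation (Pd(PPh3)4, morpholine) gives the trans lactone acid F9. The dianion of F9 (LiN(i-Pr)2, 2.2 equiv, −78 °C) is protonated kinetically with 2,6-di-tert-butylphenol on the face away from the C9 ring system, giving the cis lactone acid F10. Reduction of the lactone carbonyl of its lithium salt (LiBH4, THF) and acidification moves the lactone onto the new C13 hydroxyl, giving the hydroxy lactone F11. Silylation (t-BuMe2SiCl, imidazole) returns to the route at 26.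

Further compounds
F1 | step 4 | free cis-fused bicyclo[5.3.0]decane-1,4-dione (C5 methyl epimer not controlled; C9 CH3 and CH2CONMe2) | O=C1CCC(=O)[C@@H](C)[C@@H]2CC[C@@](C)(CC(=O)N(C)C)[C@H]12
F2 | step 4 | C4 mono-dioxolane of F1 | O=C1CCC2(OCCO2)[C@@H](C)[C@@H]2CC[C@@](C)(CC(=O)N(C)C)[C@H]12
F3 | step 4 | C1-methylidene C4 dioxolane | C=C1CCC2(OCCO2)[C@@H](C)[C@@H]2CC[C@@](C)(CC(=O)N(C)C)[C@H]12
F4 | step 4 | C1-methylidene C4 ketone with C5 monomethyl | C=C1CCC(=O)[C@@H](C)[C@@H]2CC[C@@](C)(CC(=O)N(C)C)[C@H]12
F5 | step 9 | 4-tert-butoxy-2-(hydroazulenyl)-4-oxobutanoic acid (both C11 epimers) | C=C1CCCC(C)(C)[C@@H]2CC[C@@](C)(C(CC(=O)OC(C)(C)C)C(=O)O)[C@H]12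
F6 | step 9 | tert-butyl (3S)-3-(hydroazulenyl)-4-hydroxybutanoate (C11 epimer of 20) | C=C1CCCC(C)(C)[C@@H]2CC[C@@](C)([C@H](CC(=O)OC(C)(C)C)CO)[C@H]12
F7 | step 12 | (4R)-4-(hydroazulenyl)oxolan-2-one | C=C1CCCC(C)(C)[C@@H]2CC[C@@](C)([C@@H]3COC(=O)C3)[C@H]12
F8 | step 12 | allyl 2-[trans-4-(hydroazulenyl)-2-oxooxolan-3-yl]acetate | C=C1CCCC(C)(C)[C@@H]2CC[C@@](C)([C@@H]3COC(=O)[C@H]3CC(=O)OCC=C)[C@H]12
F9 | step 12 | 2-[trans-4-(hydroazulenyl)-2-oxooxolan-3-yl]acetic acid | C=C1CCCC(C)(C)[C@@H]2CC[C@@](C)([C@@H]3COC(=O)[C@H]3CC(=O)O)[C@H]12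
F10 | step 12 | 2-[cis-4-(hydroazulenyl)-2-oxooxolan-3-yl]acetic acid | C=C1CCCC(C)(C)[C@@H]2CC[C@@](C)([C@@H]3COC(=O)[C@@H]3CC(=O)O)[C@H]12
F11 | step 12 | (4R)-4-[(1R)-2-hydroxy-1-(hydroazulenyl)ethyl]oxolan-2-one | C=C1CCCC(C)(C)[C@@H]2CC[C@@](C)([C@H](CO)[C@@H]3COC(=O)C3)[C@H]12
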